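**Retrosynthetic overview**

- The target is the mono-O-acetate of a 3,6-dihydroxy-2,5-diaryl-1,4-benzoquinone. Removing the acetyl group, protecting the phenols as benzyl ethers, and returning the quinone to its tetramethyl ether leads to a para-terphenyl with a 2,3,5,6-tetramethoxy central ring.
- The strategy rests on one feature: each 4-hydroxyphenyl ring is bonded through its ipso carbon to C2 or C5 of the cyclohexadienedione ring and carries its oxygen para to that bond. This is the pattern left when a carbon atom replaces the ring oxygen of a 4-alkoxypyrylium ion.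
- Key disconnection: both ipso–ortho bonds of each outer ring, leading back to a para-xylylene bis(phosphonium) salt on the tetramethoxybenzene core and two 4-(benzyloxy)pyrylium ions.
- Ring order: the central ring is bought as 1,2,4,5-tetramethoxybenzene, both outer benzene rings are formed together in step 4, and the central ring is then oxidised to the quinone and its oxygens are differentiated.

Key step: step 4

Remark on the chemistry: the target has no stereocentre and no stereogenic double bond, so no configuration needs to be set.

**Route**

Step 1
Reactants: 1 1,2,4,5-tetramethoxybenzene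
Product: 2 1,4-bis(bromomethyl)-2,3,5,6-tetramethoxybenzene
Conditions: (CH2O)n (excess), 33% HBr in AcOH, AcOH, 50 °C
Reagents that add atoms: formaldehyde from paraformaldehyde (two molecules), C=O; hydrogen bromide (two molecules), Br
Why: Twofold Blanc-type bromomethylation (electrophilic aromatic substitution); the only two free ring positions are para to each other and each is flanked by two methoxy groups, so hydroxymethylation and exchange of the benzylic hydroxyl for bromide can only lead to the 1,4-bis(bromomethyl) compound.

Step 2
Reactants: 2 1,4-bis(bromomethyl)-2,3,5,6-tetramethoxybenzene; 3 triphenylphosphine (two molecules)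
Product: 4 [(2,3,5,6-tetramethoxy-1,4-phenylene)bis(methylene)]bis(triphenylphosphonium) dibromide
Conditions: PPh3 (2.2 equiv), toluene, 110 °C
Reagents that add atoms: none
Why: Twofold SN2 quaternisation (phosphonium salt formation) in which each of the two electron-rich benzylic bromides takes up one molecule of the phosphine; the bis-salt should precipitate from the hot non-polar solvent.

Step 3
Reactants: 5 4H-pyran-4-one; 6 benzyl bromide
Product: 7 4-(benzyloxy)pyrylium tetrafluoroborate
Conditions: AgBF4 (1.0 equiv), CH2Cl2, 0 °C to rt, dark, dry N2; filter, precipitate with Et2O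
Reagents that add atoms: silver tetrafluoroborate, [Ag+].F[B-](F)(F)F
Why: Silver-assisted O-alkylation of the pyranone carbonyl (Meerwein-type alkylation of a vinylogous ester); the carbonyl oxygen is the most nucleophilic site because alkylation there creates the aromatic pyrylium ion, and precipitation of AgBr makes the benzyl transfer irreversible.

Step 4
Reactants: 4 [(2,3,5,6-tetramethoxy-1,4-phenylene)bis(methylene)]bis(triphenylphosphonium) dibromide; 7 4-(benzyloxy)pyrylium tetrafluoroborate (two molecules)
Product: 11 1,4-bis[4-(benzyloxy)phenyl]-2,3,5,6-tetramethoxybenzene, via bis-ylide 8 (not isolated), via bis-pyranyl phosphonium salt 9 (not isolated), via bis-dienal phosphonium salt 10 (not isolated)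
Conditions: NaN(SiMe3)2 (2.0 equiv), THF, −78 to 0 °C; transfer onto 7 (2.4 equiv), MeCN–CH2Cl2, −40 °C to rt; NaN(SiMe3)2 (2.5 equiv), −40 °C to rt, then 50 °C
Reagents that add atoms: none
Why: Each ylide carbon of 8 adds to an unsubstituted carbon next to the ring oxygen (C2) of a 4-(benzyloxy)pyrylium ion to give the 2H-pyran 9, which opens by 6π-electrocyclic reversal to the dienal 10 with the aldehyde carbon held cis to C3 across the former ring double bond; the second charge of base then regenerates a conjugated ylide whose carbon closes onto the aldehyde and expels triphenylphosphine oxide, which carries off the pyrylium oxygen. The closest known reaction type is the conversion of pyrylium salts into benzenes by alkylidene- and benzylidenetriphenylphosphoranes, the carbon counterpart of the pyrylium-to-pyridine and pyrylium-to-nitrobenzene exchanges. Each of the two benzene rings is closed by an intramolecular Wittig olefination, a 6-exo-trig addition of the ylide carbon to the aldehyde (equivalently a 6π-electrocyclisation of the phosphonio-trienolate) followed by oxaphosphetane collapse, and aromatisation makes the closure irreversible. No stereocentre is created in 11; the phosphonium-bearing carbons of 9 and 10 are stereogenic only in passing, and the 2,3-double bond of 10 can rotate once the delocalised ylide is formed. The step needs attack at C2 and not at C4 or at the benzylic carbon of the pyrylium ion: C2 and C6 are open CH positions next to the oxonium oxygen where carbon nucleophiles add kinetically at low temperature, whereas C4 is substituted and shares its positive charge with the benzyloxy oxygen, and the bulky aryl(triphenylphosphonio)methyl nucleophile disfavours both a quaternary C4 adduct and an SN2 benzyl transfer. The hexasubstituted central ring offers no competing site, so both arms should react alike and each benzyloxy group ends para to the new biaryl bond.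

Step 5
Reactants: 11 1,4-bis[4-(benzyloxy)phenyl]-2,3,5,6-tetramethoxybenzene
Product: 12 2,5-bis[4-(benzyloxy)phenyl]-3,6-dimethoxycyclohexa-2,5-diene-1,4-dione
Conditions: (NH4)2Ce(NO3)6 (2.5 equiv), MeCN–H2O, 0 °C
Reagents that add atoms: water (two molecules), O
Why: Oxidative demethylation of a para-dimethoxyarene by tetravalent cerium; the tetramethoxy ring is by far the most easily oxidised arene, its radical cation takes up water at a methoxy-bearing carbon and loses methanol twice to give the para-quinone, while the two remaining methoxy groups stay as vinylogous esters and the aryl benzyl ethers are not touched.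

Step 6
Reactants: 12 2,5-bis[4-(benzyloxy)phenyl]-3,6-dimethoxycyclohexa-2,5-diene-1,4-dione
Product: 13 2,5-bis[4-(benzyloxy)phenyl]-3,6-dihydroxycyclohexa-2,5-diene-1,4-dione
Conditions: 2 M NaOH aq, 1,4-dioxane, 70 °C, N2; then cold 1 M HCl
Reagents that add atoms: sodium hydroxide (two molecules), [Na+].[OH-]
Why: Saponification of a vinylogous ester by conjugate addition–elimination of hydroxide at the two methoxy-bearing quinone carbons; the dianion that results resists further attack, and aryl benzyl ethers are stable to aqueous base.

Step 7
Reactants: 13 2,5-bis[4-(benzyloxy)phenyl]-3,6-dihydroxycyclohexa-2,5-diene-1,4-dione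
Product: 14 2,5-bis[4-(benzyloxy)phenyl]-4-hydroxy-3,6-dioxocyclohexa-1,4-dien-1-yl acetate
Conditions: Et3N (2.2 equiv), Ac2O (1.0 equiv), CH2Cl2, −20 to 0 °C; cold dilute citric acid work-up
Reagents that add atoms: acetic anhydride, CC(=O)OC(C)=O
Why: O-Acylation of an acidic enol (vinylogous carboxylic acid) with one equivalent of anhydride; with two equivalents of amine 13 reacts as its dianion, which is a better nucleophile than the mono-anion of 14 left after the first acylation, so the reaction should stop largely at the monoacetate.

Step 8
Reactants: 14 2,5-bis[4-(benzyloxy)phenyl]-4-hydroxy-3,6-dioxocyclohexa-1,4-dien-1-yl acetate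
Product: 16 4-hydroxy-2,5-bis(4-hydroxyphenyl)-3,6-dioxocyclohexa-1,4-dien-1-yl acetate, via hydroquinone monoacetate 15 (not isolated)
Conditions: H2 (1 atm), Pd/C (10% palladium on carbon), EtOAc, rt; filter, then stir under air, rt
Reagents that add atoms: none
Why: Catalytic hydrogenolysis of the two aryl benzyl ethers under neutral conditions spares the acetate; the quinone is reduced at the same time to hydroquinone 15, in which an acetyl shift between neighbouring oxygens is degenerate, and autoxidation in air restores the para-quinone across the two free para hydroxyl groups to give the target.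

**Compound list**

1 | 1,2,4,5-tetramethoxybenzene | COc1cc(OC)c(OC)cc1OC | starting material
2 | 1,4-bis(bromomethyl)-2,3,5,6-tetramethoxybenzene | COc1c(OC)c(CBr)c(OC)c(OC)c1CBr | intermediate
3 | triphenylphosphine | c1ccc(P(c2ccccc2)c2ccccc2)cc1 | starting material
4 | [(2,3,5,6-tetramethoxy-1,4-phenylene)bis(methylene)]bis(triphenylphosphonium) dibromide | COc1c(OC)c(C[P+](c2ccccc2)(c2ccccc2)c2ccccc2)c(OC)c(OC)c1C[P+](c1ccccc1)(c1ccccc1)c1ccccc1.[Br-].[Br-] | intermediate
5 | 4H-pyran-4-one | O=c1ccocc1 | starting material
6 | benzyl bromide | BrCc1ccccc1 | starting material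
7 | 4-(benzyloxy)pyrylium tetrafluoroborate | c1cc(OCc2ccccc2)cc[o+]1.F[B-](F)(F)F | intermediate
8 | bis-ylide: [(2,3,5,6-tetramethoxy-1,4-phenylene)dimethylidyne]bis(triphenylphosphorane) | COc1c(OC)c(C=P(c2ccccc2)(c2ccccc2)c2ccccc2)c(OC)c(OC)c1C=P(c1ccccc1)(c1ccccc1)c1ccccc1 | intermediate (not isolated)
9 | bis-pyranyl phosphonium salt: (2,3,5,6-tetramethoxy-1,4-phenylene)bis{[4-(benzyloxy)-2H-pyran-2-yl]methylene}bis(triphenylphosphonium) bis(tetrafluoroborate), mixture of diastereomers | COc1c(OC)c(C(C2C=C(OCc3ccccc3)C=CO2)[P+](c2ccccc2)(c2ccccc2)c2ccccc2)c(OC)c(OC)c1C(C1C=C(OCc2ccccc2)C=CO1)[P+](c1ccccc1)(c1ccccc1)c1ccccc1.F[B-](F)(F)F.F[B-](F)(F)F | intermediate (not isolated)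
10 | bis-dienal phosphonium salt: (2,3,5,6-tetramethoxy-1,4-phenylene)bis[4-(benzyloxy)-6-oxohexa-2,4-diene-1,1-diyl]bis(triphenylphosphonium) bis(tetrafluoroborate), aldehyde carbon cis to C3 across the 4,5-double bond, 2,3-double bond drawn trans, mixture of diastereomers at the phosphonium-bearing carbons | COc1c(OC)c(C(/C=C/C(OCc2ccccc2)=C\C=O)[P+](c2ccccc2)(c2ccccc2)c2ccccc2)c(OC)c(OC)c1C(/C=C/C(OCc1ccccc1)=C\C=O)[P+](c1ccccc1)(c1ccccc1)c1ccccc1.F[B-](F)(F)F.F[B-](F)(F)F | intermediate (not isolated)
11 | 1,4-bis[4-(benzyloxy)phenyl]-2,3,5,6-tetramethoxybenzene | COc1c(OC)c(-c2ccc(OCc3ccccc3)cc2)c(OC)c(OC)c1-c1ccc(OCc2ccccc2)cc1 | intermediate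
12 | 2,5-bis[4-(benzyloxy)phenyl]-3,6-dimethoxycyclohexa-2,5-diene-1,4-dione | COC1=C(c2ccc(OCc3ccccc3)cc2)C(=O)C(OC)=C(c2ccc(OCc3ccccc3)cc2)C1=O | intermediate
13 | 2,5-bis[4-(benzyloxy)phenyl]-3,6-dihydroxycyclohexa-2,5-diene-1,4-dione | OC1=C(c2ccc(OCc3ccccc3)cc2)C(=O)C(O)=C(c2ccc(OCc3ccccc3)cc2)C1=O | intermediate
14 | 2,5-bis[4-(benzyloxy)phenyl]-4-hydroxy-3,6-dioxocyclohexa-1,4-dien-1-yl acetate | CC(=O)OC1=C(c2ccc(OCc3ccccc3)cc2)C(=O)C(O)=C(c2ccc(OCc3ccccc3)cc2)C1=O | intermediate
15 | hydroquinone monoacetate: 2,4,5-trihydroxy-3,6-bis(4-hydroxyphenyl)phenyl acetate | CC(=O)Oc1c(O)c(-c2ccc(O)cc2)c(O)c(O)c1-c1ccc(O)cc1 | intermediate (not isolated)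
16 | 4-hydroxy-2,5-bis(4-hydroxyphenyl)-3,6-dioxocyclohexa-1,4-dien-1-yl acetate | CC(=O)OC1=C(c2ccc(O)cc2)C(=O)C(O)=C(c2ccc(O)cc2)C1=O | target

**Step count**

Total: 8 steps. Longest linear sequence: 7 steps (1 → 2 → 4 → 11 → 12 → 13 → 14 → 16); the pyrylium salt 7 is made in one step on a side branch.

**Steps most likely to fail**

Step 4. The ylide may add at C4 of the pyrylium ion with loss of benzyl alcohol, may take up the benzyl group by SN2 transfer, or the second annulation may stall after the first ring has formed. The fallback sets out from 1 and builds the same two biaryl bonds by cross-coupling. Bromination of 1 (Br2, CH2Cl2, 0 °C) should give 1,4-dibromo-2,3,5,6-tetramethoxybenzene F1. A twofold Suzuki–Miyaura coupling of F1 with commercial 4-(benzyloxy)phenylboronic acid (OB(O)c1ccc(OCc2ccccc2)cc1; Pd(OAc)2, SPhos, K3PO4, toluene–H2O, 100 °C) would then deliver 11, where the route is rejoined at step 5. This path also avoids the pyrylium salt 7.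

Step 7. Acylation may run on to the diacetate while diol remains, or the vinylogous anhydride may be cleaved again on work-up. The fallback sets out from 13 and reaches the monoacetate from the other side. Exhaustive acetylation (Ac2O, pyridine, catalytic DMAP, rt) should give 2,5-bis[4-(benzyloxy)phenyl]-3,6-dioxocyclohexa-1,4-diene-1,4-diyl diacetate F2. Controlled mono-deacylation of F2 (aqueous NaHCO3, THF, 0 °C, then cold dilute acid) is expected to stop after one acetate, because the hydroxyquinone anion formed by the first cleavage deactivates the remaining acetate towards hydroxide. This returns to the route at 14.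

Step 8. The leuco compound formed by reduction of the quinone may reoxidise sluggishly or lose its acetyl group, and hydrogenolysis of the second benzyl ether may be slow on the poorly soluble intermediate. The fallback sets out from 14 and removes the benzyl groups without a reducing agent. Treatment with BCl3 and pentamethylbenzene as cation scavenger (CH2Cl2, −78 °C, quench with MeOH–CH2Cl2 at low temperature) should cleave both aryl benzyl ethers while the quinone stays in its oxidised state, and it arrives directly at 16. No new isolated compound arises on this path (F0).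

Further compounds
F1 | step 4 | 1,4-dibromo-2,3,5,6-tetramethoxybenzene | COc1c(OC)c(Br)c(OC)c(OC)c1Br
F2 | step 7 | 2,5-bis[4-(benzyloxy)phenyl]-3,6-dioxocyclohexa-1,4-diene-1,4-diyl diacetate | CC(=O)OC1=C(c2ccc(OCc3ccccc3)cc2)C(=O)C(OC(C)=O)=C(c2ccc(OCc3ccccc3)cc2)C1=O
F0 | step 8 | none | none
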